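**Assumption:** the target has no stereocentre, so no enantiocontrol is needed; 2-bromo-6-methoxyphenol (6-bromoguaiacol) is taken as an inexpensive catalogue compound.

## Retrosynthetic overview

- Target ⇒ 3-bromo-5-methylcatechol by two electrophilic brominations ⇒ 2-bromo-6-methoxy-4-methylphenol by O-demethylation.
- Ar–CH3 ⇒ Ar–CH2NMe3+ (reductive C–N cleavage through a p-quinone methide) ⇒ Ar–CH2NMe2.
- Key C–C disconnection: the Ar–CH2N bond, made by a phenolic Mannich reaction of 2-bromo-6-methoxyphenol with formaldehyde and dimethylamine. Br and OMe block both ortho positions, so only the para carbon can react, and that Br stays in the target.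
- Rings: the single benzene ring is bought with the starting phenol; no ring is formed in the route.

## Route

Step 1
Reactants: 1 2-bromo-6-methoxyphenol; 2 formaldehyde; 3 dimethylamine
Product: 5 2-bromo-4-[(dimethylamino)methyl]-6-methoxyphenol, via N,N-dimethylmethaniminium 4 (not isolated)
Conditions: 37% aq. CH2O (1.5 equiv), 40% aq. Me2NH (1.5 equiv), EtOH, reflux, 12 h
Reagents that add atoms: formaldehyde C=O; dimethylamine CNC
Why: Phenolic Mannich reaction in which the phenol(ate) of 1 acts as the enol partner and attacks iminium 4 at its only free ortho/para carbon (C4, para to OH, since both ortho positions carry Br and OMe), then re-aromatises; no stereocentre is formed.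

Step 2
Reactants: 5 2-bromo-4-[(dimethylamino)methyl]-6-methoxyphenol; 6 iodomethane
Product: 7 (3-bromo-4-hydroxy-5-methoxyphenyl)-N,N,N-trimethylmethanaminium iodide
Conditions: MeI (1.5 equiv), acetone, rt, 12 h, dark; filter the precipitate
Reagents that add atoms: iodomethane CI
Why: Menshutkin N-alkylation, in which the tertiary amine is far more nucleophilic than the un-ionised, hindered phenol, so without base MeI gives the crystalline methiodide selectively.

Step 3
Reactants: 7 (3-bromo-4-hydroxy-5-methoxyphenyl)-N,N,N-trimethylmethanaminium iodide
Product: 9 2-bromo-6-methoxy-4-methylphenol, via 2-bromo-6-methoxy-4-methylidenecyclohexa-2,5-dien-1-one 8 (not isolated)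
Conditions: NaBH4 (4 equiv), DMSO, 70 °C, 3 h; then aq. NH4Cl
Reagents that add atoms: none
Why: Reductive deamination of a Mannich methiodide, in which the phenoxide of 7 expels NMe3 by 1,6-elimination to give p-quinone methide 8, which takes up hydride by 1,6-conjugate addition and re-aromatises, while the aryl bromide is inert to NaBH4.

Step 4
Reactants: 9 2-bromo-6-methoxy-4-methylphenol
Product: 11 3-bromo-5-methylbenzene-1,2-diol, via 2,4-dibromo-6-methyl-1,3,2-benzodioxaborole 10 (not isolated)
Conditions: BBr3 (2.5 equiv), CH2Cl2, −78 °C → rt, 4 h; then H2O, 0 °C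
Reagents that add atoms: none
Why: Lewis-acid aryl methyl ether cleavage, in which boron binds the phenol oxygen and the neighbouring OMe, bromide removes the methyl by SN2 to give cyclic borate 10, and water hydrolyses the B–O bonds, leaving ArBr and ArCH3 untouched.

Step 5
Reactants: 11 3-bromo-5-methylbenzene-1,2-diol; 12 bromine
Product: 15 3,4,6-tribromo-5-methylbenzene-1,2-diol, via 3,4-dibromo-5-methylbenzene-1,2-diol 13 (not isolated), via 3,6-dibromo-4-methylbenzene-1,2-diol 14 (not isolated)
Conditions: Br2 (2.2 equiv), AcOH, 10 °C → rt, 3 h; aq. Na2S2O4 wash; recrystallise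
Reagents that add atoms: bromine BrBr
Why: Electrophilic aromatic bromination, in which the two remaining ring positions are para and ortho to the C1 hydroxyl, so the activated catechol takes up exactly two bromines through either dibromide 13 or 14 (both converge on 15), and the dithionite wash returns any o-quinone to the catechol.

## Compound list

1 | 2-bromo-6-methoxyphenol | COc1cccc(Br)c1O | starting material
2 | formaldehyde | C=O | starting material
3 | dimethylamine | CNC | starting material
4 | N,N-dimethylmethaniminium | C=[N+](C)C | intermediate
5 | 2-bromo-4-[(dimethylamino)methyl]-6-methoxyphenol | COc1cc(CN(C)C)cc(Br)c1O | intermediate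
6 | iodomethane | CI | starting material
7 | (3-bromo-4-hydroxy-5-methoxyphenyl)-N,N,N-trimethylmethanaminium iodide | COc1cc(C[N+](C)(C)C)cc(Br)c1O.[I-] | intermediate
8 | 2-bromo-6-methoxy-4-methylidenecyclohexa-2,5-dien-1-one | C=C1C=C(Br)C(=O)C(OC)=C1 | intermediate
9 | 2-bromo-6-methoxy-4-methylphenol | COc1cc(C)cc(Br)c1O | intermediate
10 | 2,4-dibromo-6-methyl-1,3,2-benzodioxaborole | Cc1cc(Br)c2OB(Br)Oc2c1 | intermediate
11 | 3-bromo-5-methylbenzene-1,2-diol | Cc1cc(O)c(O)c(Br)c1 | intermediate
12 | bromine | BrBr | starting material
13 | 3,4-dibromo-5-methylbenzene-1,2-diol | Cc1cc(O)c(O)c(Br)c1Br | intermediate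
14 | 3,6-dibromo-4-methylbenzene-1,2-diol | Cc1cc(Br)c(O)c(O)c1Br | intermediate
15 | 3,4,6-tribromo-5-methylbenzene-1,2-diol | Cc1c(Br)c(O)c(O)c(Br)c1Br | target

## Summary

Total step count: 5. Longest linear sequence: 5 steps (1 → 5 → 7 → 9 → 11 → 15).

Three steps most likely to fail, each with a fallback:

- **Step 1.** The Mannich reaction on a bromine-deactivated, doubly ortho-blocked phenol may be slow or give diarylmethane. The fallback sets out from 1 and hydroxymethylates it instead (Lederer–Manasse aldol-type addition of the phenoxide to formaldehyde; 37% aq. CH2O, NaOH, H2O, 40 °C). This gives 2-bromo-4-(hydroxymethyl)-6-methoxyphenol F1. The p-hydroxybenzylic alcohol is then deoxygenated by ionic hydrogenation (Et3SiH, TFA, CH2Cl2, 0 °C → rt). The fallback comes back to the route at 9, bypassing 5 and 7.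

- **Step 3.** The quinone methide may be trapped by other nucleophiles, or the elimination may be incomplete. The fallback sets out from 5 and uses catalytic hydrogenolysis (H2 10 bar, 10% Pd/C, EtOH–AcOH, 80 °C). This cleaves the benzylic C–N bond and, knowingly, the aryl C–Br bond as well, to give 2-methoxy-4-methylphenol F2. The bromine is then put back ortho to the hydroxyl by amine-catalysed ortho-bromination (NBS, cat. i-Pr2NH, CH2Cl2, 0 °C). The fallback comes back to the route at 9.

- **Step 5.** The free catechol may be oxidised to the o-quinone, or bromination may occur at the benzylic position. The fallback sets out from 9 and brominates the oxidation-resistant monomethyl ether first (Br2 2.2 equiv, NaOAc, AcOH, rt), at the positions para and ortho to OMe. This gives 2,3,5-tribromo-6-methoxy-4-methylphenol F3. The ether is then cleaved last with BBr3 (CH2Cl2, −78 °C → rt; H2O). The fallback comes back to the route at 15.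

## Further compounds

F1 | step 1 | 2-bromo-4-(hydroxymethyl)-6-methoxyphenol | COc1cc(CO)cc(Br)c1O
F2 | step 3 | 2-methoxy-4-methylphenol | COc1cc(C)ccc1O
F3 | step 5 | 2,3,5-tribromo-6-methoxy-4-methylphenol | COc1c(O)c(Br)c(Br)c(C)c1Br
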